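The target is cut at C8, the only stereocentre, which sits between the aryl ether oxygen of ring B (the vanillate ring), the ketone carbon C7 on ring A (the syringyl ring) and the hydroxymethyl carbon C9. A rhodium ketocarbenoid, a phenol and formaldehyde supply exactly these three neighbours, so one catalytic three-component coupling forms O–C8 and C8–C9 and sets C8 as R under chiral phosphoric acid control. The precursor is the diazomethyl ketone of ring A with its phenol capped as a 4-methoxybenzyl ether; the partner is 4-methoxybenzyl vanillate, so one mild acidolysis afterwards frees phenol and acid together.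

Key step: step 4

Remarks on the chemistry (assumptions):
- C8 is R in 9 and in 10 (priorities: aryl ether O > C7 > C9 > H).
- The phosphoric acid TRIP, 3,3'-bis(2,4,6-triisopropylphenyl)-1,1'-binaphthyl-2,2'-diyl hydrogen phosphate, is used as the enantiomer that gives the R series, as judged from the first run.
- Both masked groups are 4-methoxybenzyl: one reagent installs them and one cold acidolysis removes them, so no hydrogenation is needed next to the aryl ketone and the C8–O bond.
- The diazo ketone is made from the methyl ketone by diazo transfer, which avoids an acid chloride and HCl.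
- Formaldehyde is used as dry monomer, because water would compete with the phenol for the carbenoid.

Step 1
Reactants: 1 acetosyringone (1-(4-hydroxy-3,5-dimethoxyphenyl)ethan-1-one)
Product: 2 1-{3,5-dimethoxy-4-[(4-methoxybenzyl)oxy]phenyl}ethan-1-one
Conditions: 4-MeOC6H4CH2Cl (1.2 equiv), K2CO3, KI (cat.), DMF, 60 °C
Reagents that add atoms: 4-methoxybenzyl chloride, COc1ccc(CCl)cc1
Why: Williamson ether synthesis, in which K2CO3 ionises the acidic para-acyl phenol and the phenoxide displaces chloride from the benzylic halide (SN2, iodide-assisted) while the methyl ketone is inert to carbonate.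

Step 2
Reactants: 2 1-{3,5-dimethoxy-4-[(4-methoxybenzyl)oxy]phenyl}ethan-1-one
Product: 4 2-diazo-1-{3,5-dimethoxy-4-[(4-methoxybenzyl)oxy]phenyl}ethan-1-one, via trifluoroacetyl ketone 3 (not isolated)
Conditions: LiN(SiMe3)2, THF, −78 °C; CF3CO2CH2CF3, −78 °C; cold 1 M HCl quench, crude carried on; then 4-AcNHC6H4SO2N3, Et3N, H2O (1 equiv), MeCN, rt
Reagents that add atoms: 4-acetamidobenzenesulfonyl azide, CC(=O)Nc1ccc(cc1)S(=O)(=O)N=[N+]=[N-] (the two diazo nitrogens); 2,2,2-trifluoroethyl trifluoroacetate, O=C(OCC(F)(F)F)C(F)(F)F (the CF3CO group of 3 only)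
Why: Claisen-type trifluoroacetylation of the lithium enolate followed by Regitz diazo transfer, in which the acidic 1,3-diketone 3 takes N2 from the sulfonyl azide at the future C8 and passes its trifluoroacetyl group to the sulfonamide nitrogen, a standard sequence for aryl methyl ketones that uses no acid able to touch the 4-methoxybenzyl ether.

Step 3
Reactants: 5 vanillic acid (4-hydroxy-3-methoxybenzoic acid)
Product: 6 4-methoxybenzyl 4-hydroxy-3-methoxybenzoate
Conditions: 4-MeOC6H4CH2Cl (1.05 equiv), KHCO3, KI (cat.), DMF, 40 °C
Reagents that add atoms: 4-methoxybenzyl chloride, COc1ccc(CCl)cc1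
Why: Chemoselective carboxylate O-alkylation (SN2 esterification), since hydrogencarbonate deprotonates only the carboxylic acid and the far less acidic phenol stays free for the key step.

Step 4
Reactants: 4 2-diazo-1-{3,5-dimethoxy-4-[(4-methoxybenzyl)oxy]phenyl}ethan-1-one; 6 4-methoxybenzyl 4-hydroxy-3-methoxybenzoate; 7 formaldehyde (dry monomer, freshly cracked from paraformaldehyde)
Product: 9 4-methoxybenzyl 4-{[(2R)-1-{3,5-dimethoxy-4-[(4-methoxybenzyl)oxy]phenyl}-3-hydroxy-1-oxopropan-2-yl]oxy}-3-methoxybenzoate, via enol 8 (not isolated)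
Conditions: Rh2(OAc)4 (2 mol %), TRIP (10 mol %, enantiomer giving (R)-9), 6 (2 equiv), 7 (5 equiv, ca. 1 M in THF), 4 Å molecular sieves, CH2Cl2, 0 °C, 4 added by syringe pump over 2 h
Reagents that add atoms: none
Why: Proposed new method: Rh2(OAc)4 (divalent rhodium) releases N2 from 4 to give an electrophilic ketocarbenoid, the phenol oxygen of 6 adds to it, and the oxonium ylide relaxes by proton transfer to the Z enol 8 with a nucleophilic C8; the phosphoric acid holds this enol by its O–H and formaldehyde by its carbonyl oxygen in one hydrogen-bonded array, so C8 adds to C9 before the enol can ketonise to the plain O–H insertion product. The closest known reaction type is the Rh2(OAc)4 and chiral phosphoric acid co-catalysed three-component coupling of diazo carbonyl compounds, alcohols or water and imines or aldehydes through trapped oxonium ylides or enols; new here is the set of acceptor-only diazo ketone, phenol and formaldehyde, which leaves a tertiary C8–H stereocentre. No ring closes in this step. C8 is the only new stereocentre and its R configuration is catalyst-controlled, the 3,3'-aryl groups of the phosphate covering one face of the planar enol while the bound formaldehyde is delivered to the other. The step needs carbenoid attack on O–H and not on an arene, on the carbonyl of 7 or on water, which is secured because the phenol of 6 is the only O–H donor (every other hydroxyl in 4 and 6 is capped as a 4-methoxybenzyl ether or ester), is used in excess against slowly added 4, and meets only dry formaldehyde; it also needs C–C bond formation to outrun the proton shift, which the small, highly electrophilic aldehyde in excess favours. The neutral medium keeps the product from retro-aldol cleavage, dehydration and epimerisation at C8.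

Step 5
Reactants: 9 4-methoxybenzyl 4-{[(2R)-1-{3,5-dimethoxy-4-[(4-methoxybenzyl)oxy]phenyl}-3-hydroxy-1-oxopropan-2-yl]oxy}-3-methoxybenzoate
Product: 10 4-{[(2R)-3-hydroxy-1-(4-hydroxy-3,5-dimethoxyphenyl)-1-oxopropan-2-yl]oxy}-3-methoxybenzoic acid (CNP0507417.1)
Conditions: CF3CO2H (10 vol %), anisole (10 equiv), CH2Cl2, 0 °C; evaporation with toluene; MeOH, rt
Reagents that add atoms: none
Why: Acidolysis (SN1-type cleavage of the two benzylic C–O bonds with Friedel–Crafts capture of the 4-methoxybenzyl cation by anisole), which should run in dilute cold acid without base, so that the C8–H stereocentre, the β-hydroxy ketone and the C8–O aryl ether are left untouched.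

Compound list
1 | acetosyringone, 1-(4-hydroxy-3,5-dimethoxyphenyl)ethan-1-one | CC(=O)c1cc(OC)c(O)c(OC)c1 | starting material
2 | 1-{3,5-dimethoxy-4-[(4-methoxybenzyl)oxy]phenyl}ethan-1-one | COc1ccc(COc2c(OC)cc(cc2OC)C(C)=O)cc1 | intermediate
3 | 1-{3,5-dimethoxy-4-[(4-methoxybenzyl)oxy]phenyl}-4,4,4-trifluorobutane-1,3-dione | COc1ccc(COc2c(OC)cc(cc2OC)C(=O)CC(=O)C(F)(F)F)cc1 | intermediate (not isolated)
4 | 2-diazo-1-{3,5-dimethoxy-4-[(4-methoxybenzyl)oxy]phenyl}ethan-1-one | COc1ccc(COc2c(OC)cc(cc2OC)C(=O)C=[N+]=[N-])cc1 | intermediate (precursor of the key step)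
5 | vanillic acid, 4-hydroxy-3-methoxybenzoic acid | COc1cc(C(=O)O)ccc1O | starting material
6 | 4-methoxybenzyl 4-hydroxy-3-methoxybenzoate | COc1cc(C(=O)OCc2ccc(OC)cc2)ccc1O | intermediate
7 | formaldehyde | C=O | starting material
8 | 4-methoxybenzyl 4-{[(Z)-2-{3,5-dimethoxy-4-[(4-methoxybenzyl)oxy]phenyl}-2-hydroxyethenyl]oxy}-3-methoxybenzoate | COc1cc(C(=O)OCc2ccc(OC)cc2)ccc1O/C=C(\O)c1cc(OC)c(OCc2ccc(OC)cc2)c(OC)c1 | intermediate (not isolated)
9 | 4-methoxybenzyl 4-{[(2R)-1-{3,5-dimethoxy-4-[(4-methoxybenzyl)oxy]phenyl}-3-hydroxy-1-oxopropan-2-yl]oxy}-3-methoxybenzoate | COc1cc(C(=O)OCc2ccc(OC)cc2)ccc1O[C@H](CO)C(=O)c1cc(OC)c(OCc2ccc(OC)cc2)c(OC)c1 | intermediate (product of the key step)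
10 | 4-{[(2R)-3-hydroxy-1-(4-hydroxy-3,5-dimethoxyphenyl)-1-oxopropan-2-yl]oxy}-3-methoxybenzoic acid | COc1cc(C(=O)O)ccc1O[C@H](CO)C(=O)c1cc(OC)c(O)c(OC)c1 | target

Total step count: 5. Longest linear sequence: 4 steps (steps 1, 2, 4 and 5, from 1 to 10); step 3 is a one-step side branch.

Steps most likely to fail

Step 4 is the main risk. Ketonisation of the enol may outrun C–C bond formation, the primary hydroxyl of the product may compete with the phenol for the carbenoid, or the phosphate may discriminate the two enol faces poorly. The fallback uses known chemistry only, sets out from 4 and 6 and comes back at 9. Rh2(OAc)4-catalysed O–H insertion of 4 into the phenol of 6 without aldehyde (CH2Cl2, rt, through enol 8) should give the achiral ether ketone 4-methoxybenzyl 4-(2-{3,5-dimethoxy-4-[(4-methoxybenzyl)oxy]phenyl}-2-oxoethoxy)-3-methoxybenzoate F1; this is also what the failed key step would leave. Aldol hydroxymethylation of F1 with 37 % aqueous formaldehyde (1.1 equiv) and catalytic K2CO3 in acetone at rt, the usual reaction of 2-aryloxy aryl ketones, should give racemic 4-methoxybenzyl 4-{[1-{3,5-dimethoxy-4-[(4-methoxybenzyl)oxy]phenyl}-3-hydroxy-1-oxopropan-2-yl]oxy}-3-methoxybenzoate F2. Preparative chromatography on a polysaccharide chiral stationary phase then separates 9 from its (2S) enantiomer F3. F3 can be returned to F2 with a trace of Et3N, since C8–H is acidic, and recycled.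

Step 5 is the second risk. Acid-promoted enolisation could erode the configuration at C8, the β-hydroxy ketone could dehydrate, or the 4-methoxybenzyl cation could re-alkylate the product. The fallback sets out from 9 and arrives directly at 10 by a neutral, reductive cleavage instead of a cationic one: H2 (1 atm), palladium on carbon (Pd/C), EtOAc, rt. Both benzylic C–O bonds (ester and ether) are hydrogenolysed; the run is stopped as soon as 9 is consumed so that the aryl ketone and the C8–O bond are not reduced. No new compound is made.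

Step 2 is the third risk. The enolate may self-condense before trifluoroacetylation, the activating group may be lost hydrolytically before diazo transfer, or the diazo ketone may decompose on purification. The fallback sets out from 2 and comes back at 4. α-Bromination with PhNMe3Br3 in THF at 0 °C should give 2-bromo-1-{3,5-dimethoxy-4-[(4-methoxybenzyl)oxy]phenyl}ethan-1-one F4. Treatment of F4 with N,N'-ditosylhydrazine and DBU in THF at 0 °C alkylates the hydrazine and eliminates sulfinate twice (Bamford–Stevens-type), passing through the glyoxal tosylhydrazone N'-[(E)-2-{3,5-dimethoxy-4-[(4-methoxybenzyl)oxy]phenyl}-2-oxoethylidene]-4-methylbenzenesulfonohydrazide F5 (not isolated) to 4.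

Further compounds
F1 | step 4 | 4-methoxybenzyl 4-(2-{3,5-dimethoxy-4-[(4-methoxybenzyl)oxy]phenyl}-2-oxoethoxy)-3-methoxybenzoate | COc1cc(C(=O)OCc2ccc(OC)cc2)ccc1OCC(=O)c1cc(OC)c(OCc2ccc(OC)cc2)c(OC)c1
F2 | step 4 | racemic 4-methoxybenzyl 4-{[1-{3,5-dimethoxy-4-[(4-methoxybenzyl)oxy]phenyl}-3-hydroxy-1-oxopropan-2-yl]oxy}-3-methoxybenzoate | COc1cc(C(=O)OCc2ccc(OC)cc2)ccc1OC(CO)C(=O)c1cc(OC)c(OCc2ccc(OC)cc2)c(OC)c1
F3 | step 4 | 4-methoxybenzyl 4-{[(2S)-1-{3,5-dimethoxy-4-[(4-methoxybenzyl)oxy]phenyl}-3-hydroxy-1-oxopropan-2-yl]oxy}-3-methoxybenzoate | COc1cc(C(=O)OCc2ccc(OC)cc2)ccc1O[C@@H](CO)C(=O)c1cc(OC)c(OCc2ccc(OC)cc2)c(OC)c1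
F0 | step 5 | none | none
F4 | step 2 | 2-bromo-1-{3,5-dimethoxy-4-[(4-methoxybenzyl)oxy]phenyl}ethan-1-one | COc1ccc(COc2c(OC)cc(cc2OC)C(=O)CBr)cc1
F5 | step 2 | N'-[(E)-2-{3,5-dimethoxy-4-[(4-methoxybenzyl)oxy]phenyl}-2-oxoethylidene]-4-methylbenzenesulfonohydrazide | COc1ccc(COc2c(OC)cc(cc2OC)C(=O)/C=N/NS(=O)(=O)c2ccc(C)cc2)cc1
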